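## Analysis of the target

Flavanone numbering is used: O1, C2, C3, C4 in ring C, C4a to C8a in ring A, primed locants for ring B, and doubly primed locants for the second half.

- Target 13 is a 3,3''-biflavanone: two identical 5,7-dihydroxy-2-(4-methoxyphenyl)chroman-4-one halves joined by one C3–C3'' single bond.
- It has four contiguous stereocenters, C2, C3, C3'' and C2'', all R. A twofold axis passes through the middle of the C3–C3'' bond.
- Within each ring C the C2 aryl group and the C3–C3'' bond are cis, so H2 and H3 lie on the same face. This is expected to be the less stable arrangement, because a 2,3-trans flavanone can place both substituents equatorial. C2 also has the sense opposite to the 2S sense that chalcone isomerases deliver.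
- Sensitive sites: C3–H and C3''–H are α to ketones and can epimerise from cis to trans with acid or base. The O1–C2 bonds are β to C4=O and benzylic to an anisyl ring, so base can open ring C and racemise C2. The four phenols must stay distinct from the two anisyl methyl ethers.
- The feature that invites the chosen move: C3 and C3'' are the α-carbons of the C4 and C4'' ketones, joined head to head, and each O1–C2 bond is β to its ketone. Both rings C are therefore closed 2'-hydroxychalcones. Opening the two O–C bonds removes all four stereocenters and leaves an achiral 2,3-diaroyl-1,4-diarylbuta-1,3-diene whose central bond is C3–C3''.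
- The difficulty is therefore not the C3–C3'' bond itself. It is setting four adjacent stereocenters as one homochiral cis,cis set and carrying them to the end without acid or base.

## Retrosynthetic reasoning

**13 to 12.** Only the four O-benzyl bonds on rings A are cut. Benzyl is chosen because it falls under neutral hydrogenolysis, which touches neither the epimerisable C3 centres nor the base-labile ring C.

**12 to 10 (key disconnection).** The O1–C2 and O1''–C2'' bonds are cut, together with the C3–H and C3''–H bonds. This gives the achiral bis(2'-hydroxychalcone) 10, in which the C3–C3'' bond is the central bond of a 1,3-diene. The cut is made here because it removes both rings C and all four stereocenters in one move. Forward, a twofold enantioselective oxa-Michael addition must set C2 and C2'' under catalyst control, and the two enols that result must be protonated under kinetic control to give the cis relationship. The twofold symmetry of 10 means one catalyst acts twice with the same sense.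

**10 to 9.** One ortho O-benzyl bond per ring A is cut. Carrying the nucleophilic phenol masked until just before the key step prevents an uncatalysed, racemic ring closure at an earlier stage. The forward reaction must free exactly one ortho phenol per ring; chelation to the neighbouring carbonyl provides that selectivity.

**9 to 5 and 7 (through 8).** The two aryl–carbonyl bonds C4–C4a and C4''–C4a'' are cut. Ring A enters as aryllithium 8, made from bromide 7, and the four-carbon core as bis-Weinreb amide 5. This is a two-directional acylation of a symmetric electrophile, and the amide stops each addition at the ketone level.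

**7 to 6.** The C–Br bond is cut. Monobromination of the symmetric tris-ether 6 gives the handle for clean halogen–lithium exchange.

**5 to 4, and 4 to 1 and 2.** The amide bonds are cut back to diacid 4, and then the two C2=C3-type double bonds are cut (C2–C3 and C2''–C3'' of the target). The central C3–C3'' bond turns out to be the CH2–CH2 bond of diethyl succinate 1, so it is bought and not made. A twofold Stobbe condensation with aldehyde 2 installs both anisylidene groups with (E,E) geometry in one operation.

## Alternatives that were turned down

**Alternative 1:** the textbook disconnection of the C3–C3'' bond.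
- Forward step: oxidative homocoupling of the lithium enolate of the enantiopure monomer A1 with a divalent copper or trivalent iron oxidant.
- The new bond forms on the face of each enolate away from the C2 aryl group. The product is therefore the trans,trans dimer A2 (2R,3S,2''R,3''S), with the wrong configuration at both C3 centres.
- Correcting it needs a second enolisation and kinetic protonation on a substrate whose enolate can expel O1 and racemise C2.
- A1 needs its own enantioselective synthesis, and the coupling of two hindered α-carbons is expected to be inefficient. The key step would form one bond, close no ring and set no stereocenter that the target keeps.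

**Alternative 2:** disconnection of the four C–H bonds at C2, C3, C2'' and C3''.
- Forward step: twofold enantioselective syn-hydrogenation of the 3,3''-biflavone A3. Syn addition would give the cis relationship directly.
- Each C2=C3 bond of A3 is a tetrasubstituted vinylogous ester, and the other chromone is expected to lie nearly perpendicular and shield both faces.
- The ruthenium–carbene and rhodium–bisphosphine catalysts known for chromones are established for 2-substituted cases and also reduce C4=O, so a re-oxidation would follow.
- Hindered rotation about C3–C3'' could make A3 a pair of slowly interconverting atropisomers that respond differently to the catalyst. The risk would sit in reactivity, chemoselectivity and stereoselectivity at once.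

**Alternative 3:** disconnection of the two C2–aryl bonds.
- Forward step: twofold enantioselective conjugate addition of a 4-methoxyphenylboron reagent to the 3,3'-bichromone A4, under monovalent rhodium/chiral diene or divalent palladium/pyridine-oxazoline catalysis, with protonation setting C3.
- Acceptors substituted at the α-carbon insert slowly into aryl–metal bonds, so protodeboronation is expected to compete, most of all in the second addition.
- These reactions run in aqueous base, where C3 protonation is reversible and would drift to the trans series.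
- The step closes no ring, and A4 costs about as many steps as the precursor of the chosen key step.

Key step: step 6

Assumption: the sense of induction of the epi-quinine thiourea in step 6 is assigned by analogy with its oxa-Michael cyclisations of 2'-hydroxychalcone-type acceptors. If 10 responds in the opposite sense, the pseudoenantiomeric epi-quinidine thiourea is used and nothing else changes.

## Route

Step 1
Reactants: 1 diethyl succinate; 2 4-methoxybenzaldehyde (2.2 equiv)
Product: 4 (2E,3E)-2,3-bis(4-methoxybenzylidene)succinic acid, via half-ester 3 (not isolated)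
Conditions: KOt-Bu (4.4 equiv), t-BuOH/THF, reflux; then aq. HCl
Reagents that add atoms: none
Why: Twofold Stobbe condensation: each aldol adduct lactonises onto the neighbouring ester and opens by E1cB elimination to a carboxylate, which makes each condensation irreversible and places each aryl group trans to its carboxyl group; the C3–C3'' bond of the target is the central C–C bond of 1.

Step 2
Reactants: 4 (2E,3E)-2,3-bis(4-methoxybenzylidene)succinic acid
Product: 5 (2E,3E)-N1,N4-dimethoxy-N1,N4-dimethyl-2,3-bis(4-methoxybenzylidene)succinamide
Conditions: CDI (1,1'-carbonyldiimidazole, 2.4 equiv), CH2Cl2, rt to 40 °C; then MeNHOMe·HCl (3 equiv), rt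
Reagents that add atoms: N,O-dimethylhydroxylamine hydrochloride, CNOC.Cl
Why: Acyl imidazolide formation and aminolysis (Weinreb amide synthesis); any cyclic anhydride formed from the diacid is opened by the amine and the freed acid is re-activated by the excess CDI, so both carboxyl groups end as amides and the alkenes are untouched.

Step 3
Reactants: 6 1,3,5-tris(benzyloxy)benzene
Product: 7 2-bromo-1,3,5-tris(benzyloxy)benzene
Conditions: NBS (1.0 equiv), CH2Cl2, −20 to 0 °C
Reagents that add atoms: N-bromosuccinimide, O=C1CCC(=O)N1Br
Why: Electrophilic aromatic bromination of a strongly activated ring with three equivalent positions; one equivalent of NBS at low temperature should stop at the monobromide.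

Step 4
Reactants: 7 2-bromo-1,3,5-tris(benzyloxy)benzene (2.4 equiv); 5 (2E,3E)-N1,N4-dimethoxy-N1,N4-dimethyl-2,3-bis(4-methoxybenzylidene)succinamide
Product: 9 (2E,3E)-2,3-bis(4-methoxybenzylidene)-1,4-bis[2,4,6-tris(benzyloxy)phenyl]butane-1,4-dione, via aryllithium 8 (not isolated)
Conditions: n-BuLi, THF, −78 °C; then 5, −78 to −20 °C; aq. NH4Cl
Reagents that add atoms: none
Why: Bromine–lithium exchange followed by a twofold Weinreb ketone synthesis: the chelated tetrahedral intermediate holds each carbonyl at the ketone level until work-up, and 1,2-addition should prevail because each β-carbon carries an aryl group and each α-carbon is fully substituted.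

Step 5
Reactants: 9 (2E,3E)-2,3-bis(4-methoxybenzylidene)-1,4-bis[2,4,6-tris(benzyloxy)phenyl]butane-1,4-dione
Product: 10 (2E,3E)-1,4-bis[4,6-bis(benzyloxy)-2-hydroxyphenyl]-2,3-bis(4-methoxybenzylidene)butane-1,4-dione
Conditions: BCl3 (2.2 equiv), CH2Cl2, −78 °C; then H2O at −78 °C
Reagents that add atoms: none
Why: Chelation-controlled ether cleavage: BCl3 binds between the carbonyl oxygen and one ortho benzyloxy oxygen and chloride removes that benzyl group; once the aryloxyboron chelate has formed the carbonyl no longer activates the second ortho ether, and the para ethers and anisyl methyl ethers should not react at −78 °C.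

Step 6
Reactants: 10 (2E,3E)-1,4-bis[4,6-bis(benzyloxy)-2-hydroxyphenyl]-2,3-bis(4-methoxybenzylidene)butane-1,4-dione
Product: 12 (2R,3R,2''R,3''R)-5,7,5'',7''-tetrakis(benzyloxy)-4',4'''-dimethoxy-3,3''-biflavanone, via monocyclised flavanone 11 (not isolated)
Conditions: 1-[3,5-bis(trifluoromethyl)phenyl]-3-[(8S,9S)-6'-methoxycinchonan-9-yl]thiourea (epi-quinine thiourea, 20 mol %), toluene/CH2Cl2, −20 °C, dark; filtration through silica when 11 is consumed
Reagents that add atoms: none
Why: The quinuclidine nitrogen of the catalyst deprotonates the chelated 2'-OH of 10 while the thiourea binds the carbonyl oxygen, the phenoxide adds to the β-carbon of the (E)-enone in its s-trans conformation (intramolecular oxa-Michael addition), the enol is protonated at the α-carbon, and the sequence repeats on the second enone of 11. The closest known reaction type is the cinchona-thiourea-catalysed enantioselective cyclisation of 2'-hydroxychalcones to flavanones, run here twice in one flask on a substrate whose α-substituent is the other chalcone. Each ring C closes in the 6-endo-trig mode (O1 to C2, then O1'' to C2''); attack of a phenoxide on the remote β-carbon would need a seven-membered ring and is disfavoured. C2 and C2'' are set by the catalyst, which presents the same enantiotopic face of each enone to its phenoxide and is expected to give R at both. C3 and C3'' are set by the substrate: in the cyclic enol the C2 aryl group turns pseudoaxial to escape allylic strain with the large C3 substituent, and the proton arrives on the opposite face, which places H3 cis to H2. Because the same catalyst acts twice, a ring closure of the minor sense ends mostly in the meso (2R,2''S) diastereomer, which chromatography removes, so the enantiomeric purity of twofold-symmetric 12 should exceed the selectivity of a single closure. The step needs kinetic control: a weak amine base, a non-polar solvent and low temperature are chosen so that neither ring opening (loss of C2) nor enolisation of the product (cis to trans at C3) competes.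

Step 7
Reactants: 12 (2R,3R,2''R,3''R)-5,7,5'',7''-tetrakis(benzyloxy)-4',4'''-dimethoxy-3,3''-biflavanone
Product: 13 (2R,3R,2''R,3''R)-5,7,5'',7''-tetrahydroxy-4',4'''-dimethoxy-3,3''-biflavanone (target)
Conditions: H2 (1 atm), Pd/C (10 wt % palladium on carbon), EtOAc/THF, rt
Reagents that add atoms: none
Why: Hydrogenolysis of aryl benzyl ethers under neutral conditions, which avoid the base that would open ring C and the acid or base that would epimerise C3; O-benzyl cleavage is expected to be much faster than cleavage of the cyclic benzylic C2–O1 bond, and the reaction is stopped at full debenzylation.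

## Compound list

1 | diethyl succinate | CCOC(=O)CCC(=O)OCC | starting material
2 | 4-methoxybenzaldehyde | COc1ccc(C=O)cc1 | starting material
3 | (E)-3-(ethoxycarbonyl)-4-(4-methoxyphenyl)but-3-enoic acid (potassium salt in the flask) | OC(=O)C/C(C(=O)OCC)=C\c1ccc(OC)cc1 | intermediate (not isolated)
4 | (2E,3E)-2,3-bis(4-methoxybenzylidene)succinic acid | OC(=O)/C(=C/c1ccc(OC)cc1)/C(=C\c1ccc(OC)cc1)C(=O)O | intermediate
5 | (2E,3E)-N1,N4-dimethoxy-N1,N4-dimethyl-2,3-bis(4-methoxybenzylidene)succinamide | CON(C)C(=O)/C(=C/c1ccc(OC)cc1)/C(=C\c1ccc(OC)cc1)C(=O)N(C)OC | intermediate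
6 | 1,3,5-tris(benzyloxy)benzene | c1ccc(COc2cc(OCc3ccccc3)cc(OCc3ccccc3)c2)cc1 | starting material
7 | 2-bromo-1,3,5-tris(benzyloxy)benzene | Brc1c(OCc2ccccc2)cc(OCc2ccccc2)cc1OCc1ccccc1 | intermediate
8 | [2,4,6-tris(benzyloxy)phenyl]lithium | [Li]c1c(OCc2ccccc2)cc(OCc2ccccc2)cc1OCc1ccccc1 | intermediate (not isolated)
9 | (2E,3E)-2,3-bis(4-methoxybenzylidene)-1,4-bis[2,4,6-tris(benzyloxy)phenyl]butane-1,4-dione | O=C(c1c(OCc2ccccc2)cc(OCc2ccccc2)cc1OCc1ccccc1)/C(=C/c1ccc(OC)cc1)/C(=C\c1ccc(OC)cc1)C(=O)c1c(OCc2ccccc2)cc(OCc2ccccc2)cc1OCc1ccccc1 | intermediate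
10 | (2E,3E)-1,4-bis[4,6-bis(benzyloxy)-2-hydroxyphenyl]-2,3-bis(4-methoxybenzylidene)butane-1,4-dione | O=C(c1c(O)cc(OCc2ccccc2)cc1OCc1ccccc1)/C(=C/c1ccc(OC)cc1)/C(=C\c1ccc(OC)cc1)C(=O)c1c(O)cc(OCc2ccccc2)cc1OCc1ccccc1 | intermediate
11 | (2R,3R)-5,7-bis(benzyloxy)-3-[(E)-3-[4,6-bis(benzyloxy)-2-hydroxyphenyl]-1-(4-methoxyphenyl)-3-oxoprop-1-en-2-yl]-2-(4-methoxyphenyl)chroman-4-one | COc1ccc([C@@H]2Oc3cc(OCc4ccccc4)cc(OCc4ccccc4)c3C(=O)[C@@H]2/C(=C\c2ccc(OC)cc2)C(=O)c2c(O)cc(OCc3ccccc3)cc2OCc2ccccc2)cc1 | intermediate (not isolated)
12 | (2R,3R,2''R,3''R)-5,7,5'',7''-tetrakis(benzyloxy)-4',4'''-dimethoxy-3,3''-biflavanone | COc1ccc([C@@H]2Oc3cc(OCc4ccccc4)cc(OCc4ccccc4)c3C(=O)[C@@H]2[C@H]2C(=O)c3c(OCc4ccccc4)cc(OCc4ccccc4)cc3O[C@H]2c2ccc(OC)cc2)cc1 | intermediate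
13 | (2R,3R,2''R,3''R)-5,7,5'',7''-tetrahydroxy-4',4'''-dimethoxy-3,3''-biflavanone | COc1ccc([C@@H]2Oc3cc(O)cc(O)c3C(=O)[C@@H]2[C@H]2C(=O)c3c(O)cc(O)cc3O[C@H]2c2ccc(OC)cc2)cc1 | target

## Step count and least certain steps

Total step count: 7. Longest linear sequence: 6 (steps 1, 2, 4, 5, 6, 7); step 3 is the one-step side branch.

**Step 6 (key step).**
- What may go wrong: loss of stereocontrol. An α-branched enone twisted out of conjugation may be discriminated poorly by the catalyst. Ring opening and re-closure may erode C2. Enolisation of 11 or 12 by the amine may move C3 to the trans series.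
- Fallback, which sets out from 7 and returns at 12: it builds one half at a time with a conjugate arylation and joins the halves afterwards.
  - Aryllithium 8, made from 7, is acylated with N-methoxy-N-methylacetamide to give 1-[2,4,6-tris(benzyloxy)phenyl]ethan-1-one F1.
  - BCl3 at −78 °C removes one ortho benzyl group and gives 1-[4,6-bis(benzyloxy)-2-hydroxyphenyl]ethan-1-one F2.
  - Condensation with N,N-dimethylformamide dimethyl acetal and acid-mediated ring closure give 5,7-bis(benzyloxy)-4H-chromen-4-one F3.
  - Conjugate addition of 4-methoxyphenylboronic acid under monovalent rhodium catalysis ([RhCl(C2H4)2]2, the enantiomer of 2,5-diphenylbicyclo[2.2.2]octa-2,5-diene that leads to the 2R series, aq. KOH, dioxane) gives (R)-5,7-bis(benzyloxy)-2-(4-methoxyphenyl)chroman-4-one F4, identical with A1.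
  - The lithium enolate of F4 (LDA, THF, −78 °C) is dimerised with CuCl2 to the trans,trans dimer (2R,3S,2''R,3''S)-5,7,5'',7''-tetrakis(benzyloxy)-4',4'''-dimethoxy-3,3''-biflavanone F5, identical with A2.
  - Twofold deprotonation of F5 (LDA, −78 °C) and protonation with 2,6-di-tert-butylphenol at −78 °C, on the face away from each C2 aryl group, should give 12.

**Step 1.**
- What may go wrong: the second condensation stalls, because it needs enolisation next to a carboxylate in 3. Mono-condensed material and alkene isomers then accumulate.
- Fallback, which sets out from 2 and returns at 4: it makes the central bond by coupling instead of buying it.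
  - Wittig reaction of 2 with ethyl 2-bromo-2-(triphenylphosphoranylidene)acetate gives ethyl (Z)-2-bromo-3-(4-methoxyphenyl)acrylate F6.
  - Reductive homocoupling with zerovalent nickel generated in situ (NiCl2(PPh3)2, Zn, Et4NI, THF) proceeds with retention of alkene geometry and gives diethyl (2E,3E)-2,3-bis(4-methoxybenzylidene)succinate F7.
  - Saponification with LiOH gives 4.

**Step 4.**
- What may go wrong: incomplete twofold addition at two neighbouring hindered amides, and decay of 8 by attack on its own benzyl ethers if the mixture has to be warmed.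
- Fallback, which sets out from 5 and returns at 9: it moves the addition to the more electrophilic aldehyde level.
  - Reduction of 5 with i-Bu2AlH at −78 °C gives (2E,3E)-2,3-bis(4-methoxybenzylidene)succinaldehyde F8.
  - Addition of 8 at −78 °C gives (2E,3E)-2,3-bis(4-methoxybenzylidene)-1,4-bis[2,4,6-tris(benzyloxy)phenyl]butane-1,4-diol F9 as a mixture of diastereomers.
  - Oxidation of the two allylic, benzylic alcohols with MnO2 gives 9.

**Step 5.**
- What may go wrong: loss of a second benzyl group, or ring closure promoted by the Lewis acid, which would pre-empt step 6 without catalyst control.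
- Fallback, which sets out from 5 and returns at 10: it distinguishes the ortho oxygen from the start.
  - 3,5-Bis(benzyloxy)phenol is converted with chloromethyl methyl ether and i-Pr2NEt into 1,3-bis(benzyloxy)-5-(methoxymethoxy)benzene F10.
  - n-BuLi lithiates F10 between the methoxymethoxy and a benzyloxy group, directed by the acetal oxygen, and gives [2,4-bis(benzyloxy)-6-(methoxymethoxy)phenyl]lithium F11.
  - Addition of F11 to 5 gives (2E,3E)-1,4-bis[4,6-bis(benzyloxy)-2-(methoxymethoxy)phenyl]-2,3-bis(4-methoxybenzylidene)butane-1,4-dione F12.
  - ZnBr2 and n-PrSH in CH2Cl2 at 0 °C remove only the acetals and give 10.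

## Further compounds

F1 | step 6 | 1-[2,4,6-tris(benzyloxy)phenyl]ethan-1-one | CC(=O)c1c(OCc2ccccc2)cc(OCc2ccccc2)cc1OCc1ccccc1
F2 | step 6 | 1-[4,6-bis(benzyloxy)-2-hydroxyphenyl]ethan-1-one | CC(=O)c1c(O)cc(OCc2ccccc2)cc1OCc1ccccc1
F3 | step 6 | 5,7-bis(benzyloxy)-4H-chromen-4-one | O=c1ccoc2cc(OCc3ccccc3)cc(OCc3ccccc3)c12
F4 | step 6 | (R)-5,7-bis(benzyloxy)-2-(4-methoxyphenyl)chroman-4-one | O=C1C[C@H](c2ccc(OC)cc2)Oc2cc(OCc3ccccc3)cc(OCc3ccccc3)c12
F5 | step 6 | (2R,3S,2''R,3''S)-5,7,5'',7''-tetrakis(benzyloxy)-4',4'''-dimethoxy-3,3''-biflavanone | COc1ccc([C@@H]2Oc3cc(OCc4ccccc4)cc(OCc4ccccc4)c3C(=O)[C@H]2[C@@H]2C(=O)c3c(OCc4ccccc4)cc(OCc4ccccc4)cc3O[C@H]2c2ccc(OC)cc2)cc1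
F6 | step 1 | ethyl (Z)-2-bromo-3-(4-methoxyphenyl)acrylate | CCOC(=O)/C(Br)=C/c1ccc(OC)cc1
F7 | step 1 | diethyl (2E,3E)-2,3-bis(4-methoxybenzylidene)succinate | CCOC(=O)/C(=C/c1ccc(OC)cc1)/C(=C\c1ccc(OC)cc1)C(=O)OCC
F8 | step 4 | (2E,3E)-2,3-bis(4-methoxybenzylidene)succinaldehyde | O=C/C(=C/c1ccc(OC)cc1)/C(=C\c1ccc(OC)cc1)C=O
F9 | step 4 | (2E,3E)-2,3-bis(4-methoxybenzylidene)-1,4-bis[2,4,6-tris(benzyloxy)phenyl]butane-1,4-diol (mixture of diastereomers at the carbinol carbons) | OC(c1c(OCc2ccccc2)cc(OCc2ccccc2)cc1OCc1ccccc1)/C(=C/c1ccc(OC)cc1)/C(=C\c1ccc(OC)cc1)C(O)c1c(OCc2ccccc2)cc(OCc2ccccc2)cc1OCc1ccccc1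
F10 | step 5 | 1,3-bis(benzyloxy)-5-(methoxymethoxy)benzene | COCOc1cc(OCc2ccccc2)cc(OCc2ccccc2)c1
F11 | step 5 | [2,4-bis(benzyloxy)-6-(methoxymethoxy)phenyl]lithium | [Li]c1c(OCOC)cc(OCc2ccccc2)cc1OCc1ccccc1
F12 | step 5 | (2E,3E)-1,4-bis[4,6-bis(benzyloxy)-2-(methoxymethoxy)phenyl]-2,3-bis(4-methoxybenzylidene)butane-1,4-dione | O=C(c1c(OCOC)cc(OCc2ccccc2)cc1OCc1ccccc1)/C(=C/c1ccc(OC)cc1)/C(=C\c1ccc(OC)cc1)C(=O)c1c(OCOC)cc(OCc2ccccc2)cc1OCc1ccccc1
A1 | alternative 1 | (R)-5,7-bis(benzyloxy)-2-(4-methoxyphenyl)chroman-4-one | O=C1C[C@H](c2ccc(OC)cc2)Oc2cc(OCc3ccccc3)cc(OCc3ccccc3)c12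
A2 | alternative 1 | (2R,3S,2''R,3''S)-5,7,5'',7''-tetrakis(benzyloxy)-4',4'''-dimethoxy-3,3''-biflavanone | COc1ccc([C@@H]2Oc3cc(OCc4ccccc4)cc(OCc4ccccc4)c3C(=O)[C@H]2[C@@H]2C(=O)c3c(OCc4ccccc4)cc(OCc4ccccc4)cc3O[C@H]2c2ccc(OC)cc2)cc1
A3 | alternative 2 | 5,7,5'',7''-tetrakis(benzyloxy)-4',4'''-dimethoxy-3,3''-biflavone | COc1ccc(-c2oc3cc(OCc4ccccc4)cc(OCc4ccccc4)c3c(=O)c2-c2c(-c3ccc(OC)cc3)oc3cc(OCc4ccccc4)cc(OCc4ccccc4)c3c2=O)cc1
A4 | alternative 3 | 5,5',7,7'-tetrakis(benzyloxy)-4H,4'H-[3,3'-bichromene]-4,4'-dione | O=c1c(-c2coc3cc(OCc4ccccc4)cc(OCc4ccccc4)c3c2=O)coc2cc(OCc3ccccc3)cc(OCc3ccccc3)c12
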